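## Retrosynthetic overview
1. The last step is acid removal of two MOM groups from the (2S)-5,7-bis-MOM flavanone. No skeletal bond changes.
2. Ring C is the only ring made. Its O1–C2 bond and the C2 stereocentre come from a new chiral-phosphoric-acid dehydrative cyclisation of a racemic aldol through a syringyl para-quinone methide.
3. The C2–C3 bond comes from aldol addition of a dilithiated 3-geranyl-6-hydroxy-2,4-bis-MOM-acetophenone to O-TBS-syringaldehyde.
4. The C4–C4a bond comes from ortho-lithiation and acetylation of a symmetric 4-geranyl-3,5-bis-MOM-phenol. Its symmetry allows only the 6-geranyl pattern, never the 8-geranyl one.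
5. That phenol comes from resorcinol by MOM protection, lithiation/geranyl bromide (E-alkene kept) and Ir C–H borylation/oxidation. Rings A and B are bought and ring C is closed last.

**Assumptions**
- The target is read as 2S with an E side-chain alkene.
- The sense of induction of the new step must be found by experiment. (R)-TRIP is assumed to give 2S; if it gives 2R, (S)-TRIP is used.
- Building blocks are numbered. Auxiliary reagents are named on the "Reagents that add atoms" line.

## Route

Step 1
Reactants: 1 resorcinol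
Product: 2 1,3-bis(methoxymethoxy)benzene
Conditions: NaH (2.4 equiv), MOMCl (2.4 equiv), DMF, 0 °C to rt
Reagents that add atoms: chloromethyl methyl ether (MOMCl), COCCl
Why: Williamson-type O-alkylation of the sodium bis-phenoxide by the very reactive alpha-chloro ether is fast and complete, and the two acetal ethers are the directing groups for both later lithiations.

Step 2
Reactants: 2 1,3-bis(methoxymethoxy)benzene; 3 geranyl bromide, (2E)-1-bromo-3,7-dimethylocta-2,6-diene
Product: 5 2-[(2E)-3,7-dimethylocta-2,6-dien-1-yl]-1,3-bis(methoxymethoxy)benzene, via 2-lithio arene 4 (not isolated)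
Conditions: n-BuLi (1.1 equiv), THF, 0 °C to rt, 1.5 h; CuBr·SMe2 (10 mol%), 3 (1.1 equiv), −40 °C to rt
Reagents that add atoms: n-butyllithium, [Li]CCCC (Li of 4 only)
Why: Directed ortho-metalation occurs only at C2–H, which is flanked by two coordinating OMOM groups, and copper-assisted SN2 coupling at the primary carbon of the allylic bromide gives the linear product with the E-alkene untouched.

Step 3
Reactants: 5 2-geranyl-1,3-bis(methoxymethoxy)benzene
Product: 7 4-[(2E)-3,7-dimethylocta-2,6-dien-1-yl]-3,5-bis(methoxymethoxy)phenol, via aryl pinacol boronate 6 (not isolated)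
Conditions: [Ir(OMe)(cod)]2 (1.5 mol%), dtbpy (3 mol%), B2pin2 (1.0 equiv), THF, 60 °C; then NaBO3·4H2O (3 equiv), THF/H2O, rt
Reagents that add atoms: bis(pinacolato)diboron, CC1(C)OB(OC1(C)C)B1OC(C)(C)C(C)(C)O1 (Bpin of 6 only); sodium perborate, [Na+].[O-]OB=O (phenol O of 7)
Why: Sterically controlled iridium-catalysed aromatic C–H borylation can reach only C5–H, the one ring C–H without an ortho substituent, and perborate oxidation of the C–B bond (1,2-aryl shift) gives the phenol without epoxidising the unactivated trisubstituted alkenes.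

Step 4
Reactants: 7 4-geranyl-3,5-bis(methoxymethoxy)phenol
Product: 8 5-(1-ethoxyethoxy)-2-[(2E)-3,7-dimethylocta-2,6-dien-1-yl]-1,3-bis(methoxymethoxy)benzene (racemic at the acetal carbon)
Conditions: ethyl vinyl ether (5 equiv), PPTS (5 mol%), CH2Cl2, 0 °C to rt
Reagents that add atoms: ethyl vinyl ether, C=COCC
Why: Acid-catalysed addition of the phenol to the enol ether (acetalisation) is mild enough for the MOM groups and the diene, and gives a base-stable, lithium-coordinating acetal that is far more acid-labile than MOM.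

Step 5
Reactants: 8 1-ethoxyethyl (EE) ether of 7; 9 N-methoxy-N-methylacetamide
Product: 12 1-{3-[(2E)-3,7-dimethylocta-2,6-dien-1-yl]-6-hydroxy-2,4-bis(methoxymethoxy)phenyl}ethan-1-one, via ortho-lithiated arene 10 (not isolated), via EE-protected ketone 11 (not isolated)
Conditions: n-BuLi (1.2 equiv), TMEDA (1.2 equiv), THF, −20 to 0 °C, 1 h; 9 (1.5 equiv), −78 to 0 °C; AcOH quench, aqueous wash; crude in EtOH, PPTS (10 mol%), rt, 2 h
Reagents that add atoms: n-butyllithium, [Li]CCCC (Li of 10 only)
Why: Directed ortho-metalation at one of the two equivalent C–H sites lying between two acetal oxygens, Weinreb ketone synthesis (the stable chelate stops over-addition) and selective acetal exchange of the much more labile EE group give the ketone whose only free OH is the one remote from the geranyl chain.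

Step 6
Reactants: 13 syringaldehyde (4-hydroxy-3,5-dimethoxybenzaldehyde)
Product: 14 4-(tert-butyldimethylsilyloxy)-3,5-dimethoxybenzaldehyde
Conditions: TBSCl (1.2 equiv), imidazole (2.5 equiv), DMF, rt
Reagents that add atoms: tert-butyldimethylsilyl chloride, CC(C)(C)[Si](C)(C)Cl
Why: Imidazole-promoted silylation masks the acidic phenol so that the aldehyde stays electrophilic in the aldol step.

Step 7
Reactants: 12 acetophenone from step 5; 14 O-TBS-syringaldehyde
Product: 16 rac-3-[4-(tert-butyldimethylsilyloxy)-3,5-dimethoxyphenyl]-1-{3-[(2E)-geranyl]-6-hydroxy-2,4-bis(methoxymethoxy)phenyl}-3-hydroxypropan-1-one, via dilithio enolate phenoxide 15 (not isolated)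
Conditions: LiHMDS (2.3 equiv), THF, −78 °C, 45 min; 14 (1.1 equiv), −78 °C, 1 h; AcOH/THF quench at −78 °C
Reagents that add atoms: lithium hexamethyldisilazide, [Li]N([Si](C)(C)C)[Si](C)(C)C (Li of 15 only)
Why: Kinetic aldol addition of the dilithiated o-hydroxyacetophenone to a non-enolisable aldehyde at −78 °C with a cold acidic quench stops at the beta-hydroxy ketone without dehydration, and the carbinol centre is left racemic on purpose because it is erased in step 9.

Step 8
Reactants: 16 rac-aldol, B-ring O-TBS
Product: 17 rac-1-{3-[(2E)-geranyl]-6-hydroxy-2,4-bis(methoxymethoxy)phenyl}-3-hydroxy-3-(4-hydroxy-3,5-dimethoxyphenyl)propan-1-one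
Conditions: TBAF (1.1 equiv)/AcOH (1.5 equiv), THF, 0 °C, 20 min; pH 7 work-up, used at once
Reagents that add atoms: none
Why: Fluoride-mediated cleavage of the aryl silyl ether is very fast, and the acetic acid buffer keeps the freed phenol protonated so that retro-aldol, E1cB dehydration and premature quinone methide formation do not set in.

Step 9
Reactants: 17 rac-aldol with free 4-OH (B ring) and free 6'-OH (A ring)
Product: 19 (2S)-6-[(2E)-3,7-dimethylocta-2,6-dien-1-yl]-2-(4-hydroxy-3,5-dimethoxyphenyl)-5,7-bis(methoxymethoxy)-2,3-dihydro-4H-chromen-4-one, via para-quinone methide 18 (not isolated)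
Conditions: (R)-TRIP (10 mol%), 5 Å MS, toluene (0.02 M), −20 °C, 24–48 h, stopped at full conversion; filtered cold through a short silica plug
Reagents that add atoms: none
Why: Proposed new method: this is an enantioconvergent dehydrative oxa-1,6-cyclisation in which the chiral phosphoric acid ionises the 4-hydroxybenzylic alcohol of either enantiomer of 17 (electron push from the free syringyl OH, water taken up by the sieves) to the same planar para-quinone methide 18, then holds the quinone-methide C=O through P–OH and the 6'-OH through P=O so that the phenol adds 6-exo-trig to one face of the exocyclic methide carbon, with rearomatisation making O1–C2 bond formation effectively irreversible at −20 °C so that C2 is set as S under catalyst control, and with the 2'-oxygen blocked as OMOM so that only the 6-geranyl ring isomer can form; the closest known reaction types are phosphoric-acid-catalysed asymmetric 1,6-additions to para-quinone methides generated in situ from 4-hydroxybenzyl alcohols and the racemic oxa-Michael closure of 2'-hydroxychalcones, whereas closure of a flavanone ring through a keto-substituted quinone methide is not known.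

Step 10
Reactants: 19 (2S)-5,7-bis-MOM flavanone
Product: 20 (2S)-6-[(2E)-3,7-dimethylocta-2,6-dien-1-yl]-5,7-dihydroxy-2-(4-hydroxy-3,5-dimethoxyphenyl)-2,3-dihydro-4H-chromen-4-one (target)
Conditions: HCl (cat., about 0.3 M) in MeOH, 35 °C, 3 h; pH 6 phosphate buffer work-up
Reagents that add atoms: none
Why: Acid-catalysed transacetalisation of the two aryl MOM ethers to dimethoxymethane works in dilute methanolic HCl, under which flavanones (which racemise by base-induced retro-oxa-Michael opening) keep the 2S centre and the trisubstituted alkenes are not protonated.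

## Compound list
1 | resorcinol | Oc1cccc(O)c1 | starting material
2 | 1,3-bis(methoxymethoxy)benzene | COCOc1cccc(OCOC)c1 | intermediate
3 | geranyl bromide, (2E)-1-bromo-3,7-dimethylocta-2,6-diene | BrC/C=C(\C)CCC=C(C)C | starting material
4 | 2-lithio-1,3-bis(methoxymethoxy)benzene (not isolated) | [Li]c1c(OCOC)cccc1OCOC | intermediate
5 | 2-[(2E)-geranyl]-1,3-bis(methoxymethoxy)benzene | COCOc1cccc(OCOC)c1C/C=C(\C)CCC=C(C)C | intermediate
6 | 2-{4-[(2E)-geranyl]-3,5-bis(methoxymethoxy)phenyl}-4,4,5,5-tetramethyl-1,3,2-dioxaborolane (not isolated) | CC1(C)OB(OC1(C)C)c1cc(OCOC)c(C/C=C(\C)CCC=C(C)C)c(OCOC)c1 | intermediate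
7 | 4-[(2E)-geranyl]-3,5-bis(methoxymethoxy)phenol | Oc1cc(OCOC)c(C/C=C(\C)CCC=C(C)C)c(OCOC)c1 | intermediate
8 | 5-(1-ethoxyethoxy)-2-[(2E)-geranyl]-1,3-bis(methoxymethoxy)benzene (racemic acetal carbon) | CCOC(C)Oc1cc(OCOC)c(C/C=C(\C)CCC=C(C)C)c(OCOC)c1 | intermediate
9 | N-methoxy-N-methylacetamide | CC(=O)N(C)OC | starting material
10 | aryllithium of 8, lithiated between OEE and OMOM (not isolated) | [Li]c1c(OC(C)OCC)cc(OCOC)c(C/C=C(\C)CCC=C(C)C)c1OCOC | intermediate
11 | 1-{6-(1-ethoxyethoxy)-3-[(2E)-geranyl]-2,4-bis(methoxymethoxy)phenyl}ethan-1-one (not isolated) | CC(=O)c1c(OC(C)OCC)cc(OCOC)c(C/C=C(\C)CCC=C(C)C)c1OCOC | intermediate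
12 | 1-{3-[(2E)-geranyl]-6-hydroxy-2,4-bis(methoxymethoxy)phenyl}ethan-1-one | CC(=O)c1c(O)cc(OCOC)c(C/C=C(\C)CCC=C(C)C)c1OCOC | intermediate
13 | syringaldehyde | COc1cc(C=O)cc(OC)c1O | starting material
14 | 4-(tert-butyldimethylsilyloxy)-3,5-dimethoxybenzaldehyde | COc1cc(C=O)cc(OC)c1O[Si](C)(C)C(C)(C)C | intermediate
15 | dilithio enolate-phenoxide of 12 (not isolated) | [Li]OC(=C)c1c(O[Li])cc(OCOC)c(C/C=C(\C)CCC=C(C)C)c1OCOC | intermediate
16 | rac-aldol, B-ring O-TBS | COc1cc(C(O)CC(=O)c2c(O)cc(OCOC)c(C/C=C(\C)CCC=C(C)C)c2OCOC)cc(OC)c1O[Si](C)(C)C(C)(C)C | intermediate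
17 | rac-aldol, B-ring free phenol | COc1cc(C(O)CC(=O)c2c(O)cc(OCOC)c(C/C=C(\C)CCC=C(C)C)c2OCOC)cc(OC)c1O | intermediate
18 | 4-(3-aryl-3-oxopropylidene)-2,6-dimethoxycyclohexa-2,5-dien-1-one, para-quinone methide (not isolated) | COC1=CC(=CCC(=O)c2c(O)cc(OCOC)c(C/C=C(\C)CCC=C(C)C)c2OCOC)C=C(OC)C1=O | intermediate
19 | (2S)-6-[(2E)-geranyl]-2-(4-hydroxy-3,5-dimethoxyphenyl)-5,7-bis(methoxymethoxy)chroman-4-one | COc1cc([C@@H]2CC(=O)c3c(cc(OCOC)c(C/C=C(\C)CCC=C(C)C)c3OCOC)O2)cc(OC)c1O | intermediate
20 | (2S)-6-[(2E)-geranyl]-5,7-dihydroxy-2-(4-hydroxy-3,5-dimethoxyphenyl)chroman-4-one | COc1cc([C@@H]2CC(=O)c3c(cc(O)c(C/C=C(\C)CCC=C(C)C)c3O)O2)cc(OC)c1O | target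

## Step count and risks
Total steps: 10. Longest linear sequence: 9 (steps 1–5 and 7–10, from resorcinol).

**Risk 1, step 9 (the new cyclisation).**
- What can go wrong: quinone methide 18 may tautomerise to the chalcone, the ee may be low, or product 19 may re-ionise and racemise.
- The fallback uses known chemistry, sets out from 17 and comes back at 19.
- Heating 17 with NaOAc in EtOH at reflux dehydrates it to the (E)-2'-hydroxychalcone F1. Under the same conditions this closes by reversible oxa-Michael addition to the racemic bis-MOM flavanone F2.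
- F2 is then resolved by asymmetric transfer hydrogenation in kinetic-resolution mode: [Cp*RhCl((R,R)-TsDPEN)] (1 mol%), HCO2H/Et3N, EtOAc, rt, stopped at about 52 % conversion.
- The (R,R)-catalyst forms 4R carbinols and is matched with the 2R enantiomer, because hydride arrives anti to the 2-aryl group. It gives the cis-(2R,4R)-flavan-4-ol F3.
- The untouched (2S)-ketone 19 is separated by chromatography. The yield ceiling is 50 %.

**Risk 2, step 5 (second lithiation and acetylation).**
- What can go wrong: the doubly activated benzylic/allylic CH2 of the geranyl group may be deprotonated instead, or the hindered aryllithium may enolise the amide.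
- The fallback avoids carbanion chemistry on the ring, sets out from 7 and comes back at 12.
- Magnesium-mediated ortho-formylation of free phenol 7 (MgCl2, Et3N, paraformaldehyde, MeCN, reflux; both ortho positions are equivalent) gives 3-geranyl-6-hydroxy-2,4-bis(methoxymethoxy)benzaldehyde F4.
- MeMgBr (2.5 equiv, THF, 0 °C) adds to give the racemic 1-arylethanol F5.
- MnO2 in CH2Cl2 oxidises the benzylic alcohol to 12.

**Risk 3, step 10 (final deprotection).**
- What can go wrong: acid may close a chroman between the geranyl alkene and a flanking OH, or ionisation at C2 may erode the ee.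
- The fallback replaces Brønsted-acid solvolysis by a non-acidic protecting-group exchange, sets out from 19 and comes back at 20.
- TMSOTf (6 equiv) and 2,2'-bipyridyl (9 equiv) in MeCN at 0 °C to rt turn both aryl MOM ethers and the free 4'-OH into silyl ethers. This gives the (2S)-5,7,4'-tris(trimethylsilyl) ether F6.
- Adding water at rt hydrolyses F6 under nearly neutral conditions to 20.

Further compounds
F1 | step 9 | (E)-1-{3-[(2E)-geranyl]-6-hydroxy-2,4-bis(methoxymethoxy)phenyl}-3-(4-hydroxy-3,5-dimethoxyphenyl)prop-2-en-1-one | COc1cc(/C=C/C(=O)c2c(O)cc(OCOC)c(C/C=C(\C)CCC=C(C)C)c2OCOC)cc(OC)c1O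
F2 | step 9 | rac-6-[(2E)-geranyl]-2-(4-hydroxy-3,5-dimethoxyphenyl)-5,7-bis(methoxymethoxy)chroman-4-one | COc1cc(C2CC(=O)c3c(cc(OCOC)c(C/C=C(\C)CCC=C(C)C)c3OCOC)O2)cc(OC)c1O
F3 | step 9 | (2R,4R)-6-[(2E)-geranyl]-2-(4-hydroxy-3,5-dimethoxyphenyl)-5,7-bis(methoxymethoxy)chroman-4-ol (2,4-cis) | COc1cc([C@H]2C[C@@H](O)c3c(cc(OCOC)c(C/C=C(\C)CCC=C(C)C)c3OCOC)O2)cc(OC)c1O
F4 | step 5 | 3-[(2E)-geranyl]-6-hydroxy-2,4-bis(methoxymethoxy)benzaldehyde | O=Cc1c(O)cc(OCOC)c(C/C=C(\C)CCC=C(C)C)c1OCOC
F5 | step 5 | rac-2-(1-hydroxyethyl)-4-[(2E)-geranyl]-3,5-bis(methoxymethoxy)phenol | CC(O)c1c(O)cc(OCOC)c(C/C=C(\C)CCC=C(C)C)c1OCOC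
F6 | step 10 | (2S)-6-[(2E)-geranyl]-2-[3,5-dimethoxy-4-(trimethylsilyloxy)phenyl]-5,7-bis(trimethylsilyloxy)chroman-4-one | COc1cc([C@@H]2CC(=O)c3c(cc(O[Si](C)(C)C)c(C/C=C(\C)CCC=C(C)C)c3O[Si](C)(C)C)O2)cc(OC)c1O[Si](C)(C)C
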